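A direct plan would take ring A from (S)-carvone, add O6 and O7 by alkoxyallylboration and close ring B last, by a copper hydride reductive aldol of keto-acrylate A1 to decalin A2;
the butenolide would be joined by a Heck reaction and the two esters set after unmasking the protected trienolide A3. Its weakest steps would be:
(a) the reductive aldol closure of ring B, which would have to set the adjacent fully substituted centres C8 and C9 at once, from a flexible chain, on conformational preference alone;
(b) the run-up to A1, in which the carvone stereocentre would steer one addition and then be cut out by ozonolysis and fragmentation, and three steps would go into one methylene group;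
(c) the removal of the aryl ether from A3 with (NH4)2Ce(NO3)6, a one-electron oxidant that would meet the finished dienyl butenolide and the C3=C4 alkene four steps from the end.

**Plan of the new route**
Numbering is that of the clerodanes (ring A: C1–C5, C10; ring B: C5–C10; C11 and C20 on C9, C17 on C8, C18 on C4, C19 on C5); α is the face of C19 and C20, β that of H-10.
Cuts: C3=C4 (ring-closing metathesis), C5–C4 and C10–C1 (one conjugate addition–aldol coupling), C7–O and C8–O (osmylation), C9–C20 (Birch alkylation).
Ring B comes first and from an arene: 2,5-dimethylbenzoic acid already holds C5–C10 with C17 on C8, C19 on C5 and C11 as its carboxyl carbon; ring A closes last.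
Enabling feature: ipso-methylation and oxidation give a 2,5-cyclohexadienone whose arms differ, C5(CH3)=C10H with a free β-carbon and C7H=C8(CH3) with a blocked one, on either side of quaternary C9.
C9 then controls C10, C10 controls C5, and the axial methyl groups on C5 and C9 turn hydride and osmium to the β face, so all six centres of ring B derive from one auxiliary-set centre.
No ring closes at a stereocentre, no centre is set in an open chain, no control element is thrown away, and the only late unmasking is a fluoride desilylation.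

Key step: step 6

Remark: the (R)-auxiliary is assumed to deliver the (R) configuration at C9 in step 2 (C20 α, C11 β); if the sense were the opposite, the (S)-auxiliary would be used and nothing else would change.
Abbreviations: TBDPS = tert-butyldiphenylsilyl, TES = triethylsilyl, pin = pinacolato.

Step 1
Reactants: 1 2,5-dimethylbenzoic acid; 2 (R)-2-(methoxymethyl)pyrrolidine
Product: 4 (2,5-dimethylphenyl)[(2R)-2-(methoxymethyl)pyrrolidin-1-yl]methanone, via acid chloride 3 (not isolated)
Conditions: (COCl)2, DMF (cat.), CH2Cl2, 0 °C → rt; then 2, Et3N, CH2Cl2, 0 °C → rt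
Reagents that add atoms: none
Why: Amide formation via the acid chloride (Schotten–Baumann type) installs the proline-derived auxiliary whose methoxymethyl arm should differentiate the faces of the ipso carbon in step 2.

Step 2
Reactants: 4 auxiliary benzamide
Product: 6 [(2R)-2-(methoxymethyl)pyrrolidin-1-yl][(1R)-1,2,5-trimethylcyclohexa-2,5-dien-1-yl]methanone, via potassium amide enolate 5 (not isolated)
Conditions: K, NH3(l)/THF, t-BuOH (1 equiv), −78 °C; then MeI, −78 °C
Reagents that add atoms: iodomethane, CI
Why: Asymmetric Birch reduction–alkylation of a chiral 2-alkylbenzamide: two electrons and one proton (at C6) give amide enolate 5, whose ipso carbon should be methylated from the face not covered by the methoxymethylpyrrolidine, so C9 becomes the quaternary centre with C20 α and C11 (the amide carbon) β, and C17 and C19 stay on the two different alkenes.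

Step 3
Reactants: 6 diene amide
Product: 7 [(1R)-1,2,5-trimethylcyclohexa-2,5-dien-1-yl]methanol
Conditions: LiNH2BH3 (from BH3·NH3 and LiN(iPr)2), THF, 0 °C → rt; aq. HCl work-up
Reagents that add atoms: none
Why: Lithium amidotrihydroborate is the reagent of choice for reducing hindered tertiary amides to primary alcohols by C–N cleavage, the 1,4-diene is inert to it, and the auxiliary is recovered.

Step 4
Reactants: 7 dienyl carbinol
Product: 8 tert-butyl(diphenyl){[(1R)-1,2,5-trimethylcyclohexa-2,5-dien-1-yl]methoxy}silane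
Conditions: t-BuPh2SiCl, imidazole, DMF, rt
Reagents that add atoms: tert-butyl(chloro)diphenylsilane, CC(C)(C)[Si](Cl)(c1ccccc1)c1ccccc1
Why: Silylation of the neopentyl primary alcohol gives an acid-stable ether that is also the large group on C9 needed for facial control in step 6.

Step 5
Reactants: 8 silyl ether
Product: 9 (4R)-4-{[tert-butyl(diphenyl)silyl]oxymethyl}-2,4,5-trimethylcyclohexa-2,5-dien-1-one
Conditions: CrO3, 3,5-dimethylpyrazole, CH2Cl2, −20 °C
Reagents that add atoms: chromium trioxide, O=[Cr](=O)=O
Why: Chromium trioxide–3,5-dimethylpyrazole oxidises the doubly allylic C6 methylene of the 1,4-cyclohexadiene to the cross-conjugated dienone, which cannot aromatise because C9 is quaternary.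

Step 6
Reactants: 9 dienone; 10 [2-(1,3-dioxolan-2-yl)ethyl]magnesium bromide; 11 acetaldehyde
Product: 14 silylated aldol: ring-B enone (C6=O; C7=C8) carrying 9α-CH3; 9β-CH2OTBDPS; 10α-[2-(1,3-dioxolan-2-yl)ethyl]; 5α-CH3; 5β-CH(OTES)CH3 (both C4 epimers), via magnesium enolate 12 (not isolated), via magnesium aldolate 13 (not isolated)
Conditions: 10 (1.5 equiv), CuBr·SMe2 (15 mol %), THF, −78 → −40 °C; 11 (5 equiv), −78 °C; Et3SiOTf, 2,6-lutidine, −78 → −20 °C
Reagents that add atoms: triethylsilyl trifluoromethanesulfonate, CC[Si](CC)(CC)OS(=O)(=O)C(F)(F)F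
Why: Copper-catalysed conjugate addition of the Grignard reagent to the cross-conjugated dienone gives magnesium enolate 12, which adds to acetaldehyde at C5 to give aldolate 13, silylated in the same flask; the closest known reaction types are the three-component conjugate addition–aldol coupling of cycloalkenones and the conjugate addition to 4,4-disubstituted cyclohexa-2,5-dienones. No ring is closed; the step forms C10–C1 and C5–C4 and brings in C1–C3 and C4 with C18, all the carbons that ring A still lacks. At C10 the nucleophile should enter anti to the larger C9 substituent, the silyloxymethyl group, whose silyl ether is kept over the C5=C10 arm by the C17 methyl on the other side, so C1 becomes α and cis to C20. At C5 the aldehyde approaches the enolate anti to the new C10 chain, so C4 becomes β and C19 stays α, the trans relation the trans-decalin needs; the carbinol centre C4 is not controlled and is erased in step 12. The step needs 1,4- over 1,2-addition (copper), the C5=C10 arm over the C7=C8 arm (C8 is β,β-disubstituted and flanked by quaternary C9, whereas C10 carries hydrogen), and aldol capture faster than proton transfer from the C17 methyl (−78 °C, excess aldehyde). Silylation at low temperature keeps the congested aldolate from retro-aldol cleavage.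

Step 7
Reactants: 14 silylated aldol
Product: 15 allylic alcohol: 14 with 6α-OH in place of the ketone (C7=C8 kept)
Conditions: NaBH4, CeCl3·7H2O, MeOH, −78 → 0 °C
Reagents that add atoms: none
Why: Luche 1,2-reduction: hydride should reach C6 on the β face along the axial trajectory, anti to the axial 5α-methyl group on the adjacent quaternary carbon, and give the equatorial 6α-alcohol without touching the enone double bond, the acetal or the silyl ethers.

Step 8
Reactants: 15 allylic alcohol
Product: 16 allylic acetate: 6α-OAc; C7=C8; other groups as in 14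
Conditions: Ac2O, pyridine, DMAP (cat.), CH2Cl2, rt
Reagents that add atoms: acetic anhydride, CC(=O)OC(C)=O
Why: DMAP-catalysed acetylation of the only free hydroxyl installs the C6 acetate of the target at the outset, so O6 never needs a protecting group.

Step 9
Reactants: 16 allylic acetate
Product: 17 diol: 6α-OAc; 7β-OH; 8β-OH; 8α-CH3; other groups as in 14
Conditions: OsO4 (5 mol %), N-methylmorpholine N-oxide, acetone/H2O, rt
Reagents that add atoms: N-methylmorpholine N-oxide, C[N+]1([O-])CCOCC1; water, O
Why: Upjohn dihydroxylation of the only alkene in the molecule: osmium tetroxide should add to C7=C8 on the β face, anti to the allylic 6α-acetoxy group and to the axial methyl groups on C5 and C9, which gives the cis diol with O7 β (equatorial) and O8 β (axial) and leaves C17 α.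

Step 10
Reactants: 17 diol
Product: 18 diester: 6α-OAc; 7β-OC(O)CH(CH3)2; 8β-OH; other groups as in 14
Conditions: i-PrCOCl, pyridine, DMAP (cat.), CH2Cl2, 0 °C → rt
Reagents that add atoms: isobutyryl chloride, CC(C)C(Cl)=O
Why: Acylation with isobutyryl chloride takes the secondary 7β-hydroxyl only, because the tertiary axial 8β-hydroxyl between C7 and quaternary C9 is inert to acid chlorides under these conditions.

Step 11
Reactants: 18 diester
Product: 19 hydroxy aldehyde: 10α-(3-oxopropyl); 5β-(1-hydroxyethyl); 6α-OAc; 7β-isobutyrate; 8β-OH; 9β-CH2OTBDPS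
Conditions: 2 M HCl, THF, rt
Reagents that add atoms: water, O
Why: Dilute aqueous acid hydrolyses the dioxolane to the C3 aldehyde and removes the triethylsilyl group from O4, while the two esters and the tert-butyldiphenylsilyl ether, both stable to these conditions, stay in place.

Step 12
Reactants: 19 hydroxy aldehyde
Product: 20 keto aldehyde: 10α-(3-oxopropyl); 5β-acetyl; other groups as in 19
Conditions: Dess–Martin periodinane, NaHCO3, CH2Cl2, 0 °C → rt
Reagents that add atoms: none
Why: Dess–Martin oxidation turns both C4 epimers into one methyl ketone under neutral conditions, so the keto aldehyde is not exposed to base and cannot undergo intramolecular aldol reaction, and the tertiary 8-hydroxyl cannot be oxidised.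

Step 13
Reactants: 20 keto aldehyde
Product: 21 diene: 10α-(but-3-en-1-yl); 5β-isopropenyl; other groups as in 19
Conditions: Zn, CH2Br2, TiCl4, THF/CH2Cl2, 0 °C → rt
Reagents that add atoms: dibromomethane, BrCBr
Why: Takai–Lombardo methylenation with the non-basic zinc–titanium methylene reagent converts both the aldehyde and the hindered, enolisable methyl ketone into terminal alkenes and does not attack esters.

Step 14
Reactants: 21 diene
Product: 22 6α-acetoxy-11-(tert-butyldiphenylsilyloxy)-8β-hydroxy-7β-isobutyryloxy-12,13,14,15,16-pentanorclerod-3-ene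
Conditions: (H2IMes)(PCy3)Cl2Ru=CHPh (second-generation Grubbs catalyst, 5 mol %), CH2Cl2, 40 °C
Reagents that add atoms: none
Why: Ring-closing metathesis joins C3 to C4: the but-3-enyl and isopropenyl groups are trans and equatorial on C10 and C5, so ring A should close to the trans-decalin, the trisubstituted C3=C4 bond is fixed in position with C18 on C4, and ethene is lost.

Step 15
Reactants: 22 silyl ether
Product: 23 6α-acetoxy-7β-isobutyryloxy-12,13,14,15,16-pentanorclerod-3-ene-8β,11-diol
Conditions: HF·pyridine, pyridine, THF, 0 °C → rt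
Reagents that add atoms: none
Why: Fluoride cleaves the primary silyl ether in a buffered acidic medium in which neither the acetate nor the isobutyrate migrates to the free hydroxyl groups.

Step 16
Reactants: 23 diol
Product: 24 6α-acetoxy-8β-hydroxy-7β-isobutyryloxy-12,13,14,15,16-pentanorclerod-3-en-11-al
Conditions: Dess–Martin periodinane, NaHCO3, CH2Cl2, 0 °C
Reagents that add atoms: none
Why: Buffered Dess–Martin oxidation gives the non-enolisable C11 aldehyde under neutral conditions, which keeps the β-hydroxy aldehyde (O8–C8–C9–C11) away from the base that would start a retro-aldol cleavage.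

Step 17
Reactants: 24 aldehyde
Product: 25 6α-acetoxy-8β-hydroxy-7β-isobutyryloxy-12-(4,4,5,5-tetramethyl-1,3,2-dioxaborolan-2-yl)-13,14,15,16-tetranorcleroda-3,11E-diene
Conditions: Cl2CHB(pin), CrCl2, LiI, THF, rt
Reagents that add atoms: 2-(dichloromethyl)-4,4,5,5-tetramethyl-1,3,2-dioxaborolane, ClC(Cl)B1OC(C)(C)C(C)(C)O1
Why: Takai–Utimoto olefination: the geminal dichromium species formed from the dichloromethylboronate and divalent chromium adds to the aldehyde and eliminates to the (E)-alkenylboronate, under non-basic conditions that tolerate the esters and the free tertiary alcohol.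

Step 18
Reactants: 25 alkenylboronate; 26 4-bromofuran-2(5H)-one
Product: 27 (5R,6R,7S,8R,9R,10S)-6-acetoxy-8-hydroxy-7-isobutyryloxycleroda-3,11E,13-trien-15,16-olide (CNP0207114.1)
Conditions: 26, Pd(PPh3)4 (5 mol %), CsF, 1,2-dimethoxyethane, 60 °C
Reagents that add atoms: none
Why: Suzuki–Miyaura coupling: oxidative addition of zerovalent palladium to the vinylic C–Br bond, fluoride-assisted transmetalation of the alkenylboronate and reductive elimination form C12–C13 with retention of the E geometry, and the anhydrous fluoride base spares the acetate, the isobutyrate and the butenolide.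

**Compound list**
1 | 2,5-dimethylbenzoic acid | Cc1ccc(C)c(c1)C(O)=O | starting material
2 | (R)-2-(methoxymethyl)pyrrolidine | COC[C@H]1CCCN1 | starting material
3 | 2,5-dimethylbenzoyl chloride | Cc1ccc(C)c(c1)C(Cl)=O | intermediate
4 | (2,5-dimethylphenyl)[(2R)-2-(methoxymethyl)pyrrolidin-1-yl]methanone | COC[C@H]1CCCN1C(=O)c1cc(C)ccc1C | intermediate
5 | potassium amide enolate of the 1,4-dihydroarene (2,5-dimethylcyclohexa-2,5-dien-1-ylidene) | COC[C@H]1CCCN1C([O-])=C1C(C)=CCC(C)=C1.[K+] | intermediate
6 | [(2R)-2-(methoxymethyl)pyrrolidin-1-yl][(1R)-1,2,5-trimethylcyclohexa-2,5-dien-1-yl]methanone | COC[C@H]1CCCN1C(=O)[C@@]1(C)C(C)=CCC(C)=C1 | intermediate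
7 | [(1R)-1,2,5-trimethylcyclohexa-2,5-dien-1-yl]methanol | OC[C@@]1(C)C(C)=CCC(C)=C1 | intermediate
8 | tert-butyl(diphenyl){[(1R)-1,2,5-trimethylcyclohexa-2,5-dien-1-yl]methoxy}silane | CC(C)(C)[Si](OC[C@@]1(C)C(C)=CCC(C)=C1)(c1ccccc1)c1ccccc1 | intermediate
9 | (4R)-4-{[tert-butyl(diphenyl)silyl]oxymethyl}-2,4,5-trimethylcyclohexa-2,5-dien-1-one | CC(C)(C)[Si](OC[C@@]1(C)C(C)=CC(=O)C(C)=C1)(c1ccccc1)c1ccccc1 | intermediate
10 | [2-(1,3-dioxolan-2-yl)ethyl]magnesium bromide | Br[Mg]CCC1OCCO1 | starting material
11 | acetaldehyde | CC=O | starting material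
12 | bromomagnesium C5=C6 enolate of the C10 adduct (10α chain) | Br[Mg]OC1=C(C)[C@H](CCC2OCCO2)[C@@](C)(CO[Si](c2ccccc2)(c2ccccc2)C(C)(C)C)C(C)=C1 | intermediate
13 | bromomagnesium aldolate (5β-CH(OMgBr)CH3) | O=C1C=C(C)[C@](C)(CO[Si](c2ccccc2)(c2ccccc2)C(C)(C)C)[C@@H](CCC2OCCO2)[C@]1(C)C(C)O[Mg]Br | intermediate
14 | silylated aldol: 4-(TBDPSO-methyl)-5-[2-(1,3-dioxolan-2-yl)ethyl]-3,4,6-trimethyl-6-[1-(triethylsilyloxy)ethyl]cyclohex-2-en-1-one (9α-CH3, 9β-CH2OSi, 10α-chain, 5α-CH3; both C4 epimers) | O=C1C=C(C)[C@](C)(CO[Si](c2ccccc2)(c2ccccc2)C(C)(C)C)[C@@H](CCC2OCCO2)[C@]1(C)C(C)O[Si](CC)(CC)CC | intermediate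
15 | 6α-allylic alcohol of 14 | O[C@H]1C=C(C)[C@](C)(CO[Si](c2ccccc2)(c2ccccc2)C(C)(C)C)[C@@H](CCC2OCCO2)[C@]1(C)C(C)O[Si](CC)(CC)CC | intermediate
16 | 6α-acetate of 15 | CC(=O)O[C@H]1C=C(C)[C@](C)(CO[Si](c2ccccc2)(c2ccccc2)C(C)(C)C)[C@@H](CCC2OCCO2)[C@]1(C)C(C)O[Si](CC)(CC)CC | intermediate
17 | 6α-acetoxy-7β,8β-diol (8α-CH3) | CC(=O)O[C@H]1[C@H](O)[C@](C)(O)[C@](C)(CO[Si](c2ccccc2)(c2ccccc2)C(C)(C)C)[C@@H](CCC2OCCO2)[C@]1(C)C(C)O[Si](CC)(CC)CC | intermediate
18 | 6α-acetoxy-7β-isobutyryloxy-8β-ol | CC(=O)O[C@H]1[C@H](OC(=O)C(C)C)[C@](C)(O)[C@](C)(CO[Si](c2ccccc2)(c2ccccc2)C(C)(C)C)[C@@H](CCC2OCCO2)[C@]1(C)C(C)O[Si](CC)(CC)CC | intermediate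
19 | hydroxy aldehyde: 10α-(3-oxopropyl), 5β-(1-hydroxyethyl) | CC(=O)O[C@H]1[C@H](OC(=O)C(C)C)[C@](C)(O)[C@](C)(CO[Si](c2ccccc2)(c2ccccc2)C(C)(C)C)[C@@H](CCC=O)[C@]1(C)C(C)O | intermediate
20 | keto aldehyde: 10α-(3-oxopropyl), 5β-acetyl | CC(=O)O[C@H]1[C@H](OC(=O)C(C)C)[C@](C)(O)[C@](C)(CO[Si](c2ccccc2)(c2ccccc2)C(C)(C)C)[C@@H](CCC=O)[C@]1(C)C(C)=O | intermediate
21 | diene: 10α-(but-3-en-1-yl), 5β-isopropenyl | CC(=O)O[C@H]1[C@H](OC(=O)C(C)C)[C@](C)(O)[C@](C)(CO[Si](c2ccccc2)(c2ccccc2)C(C)(C)C)[C@@H](CCC=C)[C@]1(C)C(C)=C | intermediate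
22 | 6α-acetoxy-11-(tert-butyldiphenylsilyloxy)-8β-hydroxy-7β-isobutyryloxy-12,13,14,15,16-pentanorclerod-3-ene | CC(=O)O[C@H]1[C@H](OC(=O)C(C)C)[C@](C)(O)[C@](C)(CO[Si](c3ccccc3)(c3ccccc3)C(C)(C)C)[C@H]2CCC=C(C)[C@]12C | intermediate
23 | 6α-acetoxy-7β-isobutyryloxy-12,13,14,15,16-pentanorclerod-3-ene-8β,11-diol | CC(=O)O[C@H]1[C@H](OC(=O)C(C)C)[C@](C)(O)[C@](C)(CO)[C@H]2CCC=C(C)[C@]12C | intermediate
24 | 6α-acetoxy-8β-hydroxy-7β-isobutyryloxy-12,13,14,15,16-pentanorclerod-3-en-11-al | CC(=O)O[C@H]1[C@H](OC(=O)C(C)C)[C@](C)(O)[C@](C)(C=O)[C@H]2CCC=C(C)[C@]12C | intermediate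
25 | (E)-alkenyl pinacol boronate (C11=C12, B on C12) | CC(=O)O[C@H]1[C@H](OC(=O)C(C)C)[C@](C)(O)[C@](C)(/C=C/B3OC(C)(C)C(C)(C)O3)[C@H]2CCC=C(C)[C@]12C | intermediate
26 | 4-bromofuran-2(5H)-one | O=C1C=C(Br)CO1 | starting material
27 | CNP0207114.1, (5R,6R,7S,8R,9R,10S)-6-acetoxy-8-hydroxy-7-isobutyryloxycleroda-3,11E,13-trien-15,16-olide | CC(=O)O[C@H]1[C@H](OC(=O)C(C)C)[C@](C)(O)[C@](C)(/C=C/C2=CC(=O)OC2)[C@H]2CCC=C(C)[C@]12C | target

**Step count and risks**
Total: 18 steps. Longest linear sequence: 18 steps (1 → 27); compounds 2, 10, 11 and 26 are bought.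

The three steps most likely to fail:

First, step 6. The cuprate may add to C10 with too little preference for the α face, or the congested aldolate 13 may revert before it is silylated. The fallback sets out from 9 and comes back at 14. The conjugate addition of 10 would be run at −78 °C with Me3SiCl present, which traps the kinetic adduct irreversibly as the isolated trimethylsilyl enol ether F1. MeLi would then release the regiodefined lithium enolate, ZnCl2 would convert it into the zinc enolate, and its aldol reaction with 11 at −78 °C would give the free aldol F2. Et3SiOTf and 2,6-lutidine would convert F2 into 14.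

Second, step 17. The dichromium reagent may add too slowly to the neopentyl aldehyde, and the β-hydroxy aldehyde may be lost by retro-aldol cleavage on long exposure. The fallback sets out from 24 and comes back at 27. Me3SiOTf and 2,6-lutidine at −78 °C would give the 8-O-trimethylsilyl aldehyde F3. A Wittig reaction with the ylide of the phosphonium salt F4 (made from 4-(bromomethyl)furan-2(5H)-one and PPh3; NaN(SiMe3)2, THF, then toluene, 80 °C) would build the whole dienyl butenolide in one step as the 8-O-trimethylsilyl trienolide F5. HF·pyridine would then give 27.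

Third, step 2. Facial selection in the alkylation of enolate 5 may be low or reversed for this 2,5-dimethyl pattern. The fallback sets out from 1 and comes back at 7, and replaces auxiliary control by resolution. Birch reduction–methylation of the free acid 1 (Li, NH3/THF; MeI) would give the racemic acid F6. Crystallisation with 1-phenylethylamine (one antipode, whichever gives the less soluble salt of the (R)-acid) would give the salt F7. Acidification would give the (R)-acid F8, and LiAlH4 in THF would reduce it to 7.

**Further compounds**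
F1 | step 6 | trimethylsilyl enol ether (C5=C6) of the C10 adduct | C[Si](C)(C)OC1=C(C)[C@H](CCC2OCCO2)[C@@](C)(CO[Si](c2ccccc2)(c2ccccc2)C(C)(C)C)C(C)=C1
F2 | step 6 | free aldol, 5β-(1-hydroxyethyl) enone (both C4 epimers) | O=C1C=C(C)[C@](C)(CO[Si](c2ccccc2)(c2ccccc2)C(C)(C)C)[C@@H](CCC2OCCO2)[C@]1(C)C(C)O
F3 | step 17 | 8-O-trimethylsilyl ether of aldehyde 24 | CC(=O)O[C@H]1[C@H](OC(=O)C(C)C)[C@](C)(O[Si](C)(C)C)[C@](C)(C=O)[C@H]2CCC=C(C)[C@]12C
F4 | step 17 | [(5-oxo-2,5-dihydrofuran-3-yl)methyl]triphenylphosphonium bromide | O=C1OCC(C[P+](c2ccccc2)(c2ccccc2)c2ccccc2)=C1.[Br-]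
F5 | step 17 | 8-O-trimethylsilyl ether of 27 | CC(=O)O[C@H]1[C@H](OC(=O)C(C)C)[C@](C)(O[Si](C)(C)C)[C@](C)(/C=C/C2=CC(=O)OC2)[C@H]2CCC=C(C)[C@]12C
F6 | step 2 | rac-1,2,5-trimethylcyclohexa-2,5-diene-1-carboxylic acid | OC(=O)C1(C)C(C)=CCC(C)=C1
F7 | step 2 | 1-phenylethylammonium (R)-1,2,5-trimethylcyclohexa-2,5-diene-1-carboxylate (configuration of the amine not encoded in the SMILES) | CC([NH3+])c1ccccc1.[O-]C(=O)[C@@]1(C)C(C)=CCC(C)=C1
F8 | step 2 | (R)-1,2,5-trimethylcyclohexa-2,5-diene-1-carboxylic acid | OC(=O)[C@@]1(C)C(C)=CCC(C)=C1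
A1 | direct plan | ring-A keto-acrylate with 6-O-silyl and 7-O-aryl groups | CC(=O)[C@@H](Oc2ccc(OC)cc2)[C@H](O[Si](C)(C)C(C)(C)C)[C@@]1(C)C(C)=CCC[C@@H]1C(=C)C(=O)OC
A2 | direct plan | decalin β-hydroxy ester | CC(C)(C)[Si](C)(C)O[C@H]1[C@H](Oc3ccc(OC)cc3)[C@](C)(O)[C@](C)(C(=O)OC)[C@H]2CCC=C(C)[C@]12C
A3 | direct plan | protected dienyl butenolide | CC(C)(C)[Si](C)(C)O[C@H]1[C@H](Oc3ccc(OC)cc3)[C@](C)(O[Si](CC)(CC)CC)[C@](C)(/C=C/C3=CC(=O)OC3)[C@H]2CCC=C(C)[C@]12C
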